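**Plan**
- Retrosynthesis cuts, in this order: the two C–C bonds of the CH2 bridge between C8 of the chroman and C3 of the pyranone (ring C); the C6–acetyl bond (bromine as placeholder); both C2–CH3 bonds (back to a lactone); then C3–C4 and O1–C2 of ring B.
- Enabling feature: in ring B, C4 is a benzylic CH2 on the ring-A carbon next to the one bearing O1, and C3 carries oxygen. O1–C8a–C4a–C4 is therefore an ortho-quinone methide and C2–C3 an α-alkoxy acyl enolate.
- Forward: ring A is dressed (phenol, ortho-formyl, silyl ether, benzylic bromide), ring B closes as a lactone in the annulation, MeMgBr then acid turn the lactone carbon into the CMe2 ether carbon, acetyl replaces bromine, and the ethers are cleaved.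
- Ring C is made separately from a β-keto ester dianion and joined last through a one-carbon iminium unit at C8, the only free carbon of ring A.
- Stereochemistry: the single stereocentre, C3 (R), is set by the chiral carbene catalyst in the annulation; no later step breaks a bond to C3.

Key step: step 7

Assumption: the sense of induction for a benzyloxy-substituted azolium enolate is not established. The (5aS,10bR) triazolium salt is written; its commercially available (5aR,10bS) antipode is used instead if the first run gives the (3S) lactone.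

**Step 1**
Reactants: 1 2-bromo-1,3-dimethoxybenzene
Product: 3 4-bromo-3,5-dimethoxyphenol, via aryl pinacol boronate 2 (not isolated)
Conditions: [Ir(OMe)(cod)]2 (1.5 mol%), 4,4'-di-tert-butyl-2,2'-bipyridine, B2pin2, THF, 80 °C; then aq. NaOH, H2O2, 0 °C → rt; acidify
Reagents that add atoms: hydrogen peroxide, OO; bis(pinacolato)diboron, CC1(C)OB(OC1(C)C)B1OC(C)(C)C(C)(C)O1 (boron only in 2)
Why: Iridium-catalysed C–H borylation is sterically controlled and should take the only C–H without an ortho substituent (C5, para to bromine), and the boronate is oxidised in the same flask to the phenol (borylation–oxidation).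

**Step 2**
Reactants: 3 4-bromo-3,5-dimethoxyphenol
Product: 4 3-bromo-6-hydroxy-2,4-dimethoxybenzaldehyde
Conditions: MgCl2, Et3N, (CH2O)n, MeCN, reflux; aq. HCl
Reagents that add atoms: paraformaldehyde (as formaldehyde), C=O
Why: In the magnesium-mediated ortho-formylation of phenols (Casnati–Skattebøl) the magnesium phenoxide delivers formaldehyde to the ortho carbon and a second formaldehyde oxidises the benzylic alkoxide; the two ortho positions are equivalent and the para position is blocked by bromine.

**Step 3**
Reactants: 4 3-bromo-6-hydroxy-2,4-dimethoxybenzaldehyde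
Product: 5 3-bromo-6-{[tert-butyl(dimethyl)silyl]oxy}-2,4-dimethoxybenzaldehyde
Conditions: TBSCl, imidazole, DMF, rt
Reagents that add atoms: tert-butyl(chloro)dimethylsilane, CC(C)(C)[Si](C)(C)Cl
Why: Imidazole-promoted O-silylation of the phenol caps the oxygen that will become O1 with a fluoride-labile group.

**Step 4**
Reactants: 5 3-bromo-6-{[tert-butyl(dimethyl)silyl]oxy}-2,4-dimethoxybenzaldehyde
Product: 6 (3-bromo-6-{[tert-butyl(dimethyl)silyl]oxy}-2,4-dimethoxyphenyl)methanol
Conditions: NaBH4, THF/EtOH, –20 → 0 °C, short time; aq. NH4Cl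
Reagents that add atoms: none
Why: Borohydride reduction of the aldehyde gives the benzylic alcohol, and low temperature with a prompt quench should keep the silyl group from migrating to the benzylic oxygen.

**Step 5**
Reactants: 6 (3-bromo-6-{[tert-butyl(dimethyl)silyl]oxy}-2,4-dimethoxyphenyl)methanol
Product: 7 [4-bromo-2-(bromomethyl)-3,5-dimethoxyphenoxy](tert-butyl)dimethylsilane
Conditions: CBr4, PPh3, CH2Cl2, 0 °C; short silica plug, used at once
Reagents that add atoms: tetrabromomethane, BrC(Br)(Br)Br
Why: The Appel reaction converts the primary benzylic alcohol into the bromide under neutral conditions that spare the aryl silyl ether; the electron-rich bromide is not stored.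

**Step 6**
Reactants: 8 benzyloxyacetyl chloride
Product: 9 2-(benzyloxy)-1-(1H-imidazol-1-yl)ethan-1-one
Conditions: imidazole (2 equiv), CH2Cl2, 0 °C → rt; filter, concentrate
Reagents that add atoms: imidazole, c1c[nH]cn1
Why: N-acylation of imidazole by the acid chloride gives an acyl imidazole, an acyl donor that tolerates fluoride and is known to pass its acyl group to carbene catalysts.

**Step 7**
Reactants: 7 [4-bromo-2-(bromomethyl)-3,5-dimethoxyphenoxy](tert-butyl)dimethylsilane; 9 2-(benzyloxy)-1-(1H-imidazol-1-yl)ethan-1-one
Product: 11 (3R)-3-(benzyloxy)-6-bromo-5,7-dimethoxychroman-2-one, via ortho-quinone methide 10 (not isolated)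
Conditions: 9 (1.5 equiv), (5aS,10bR)-5a,10b-dihydro-2-(2,4,6-trimethylphenyl)-4H,6H-indeno[2,1-b]-1,2,4-triazolo[4,3-d]-1,4-oxazinium chloride (15 mol%), CsF, 18-crown-6, THF, –20 °C, slow addition of 7; pH 7 buffer work-up
Reagents that add atoms: none
Why: Fluoride removes the silyl group of 7 and the phenoxide expels bromide to give methide 10, while the carbene from the triazolium salt attacks 9, releases imidazolide and is deprotonated to a Z-configured benzyloxy azolium enolate. The enolate carbon adds to the exocyclic CH2 of 10 (C3–C4), driven by rearomatisation, and the new phenoxide then acylates on the acyl azolium carbon in a 6-exo-trig closure (O1–C2) that forms the lactone ring and frees the carbene, a formal hetero-Diels–Alder reaction. The closest known reaction type is the carbene-catalysed formal [4+2] of acyl-imidazole-derived azolium enolates with fluoride-released ortho-quinone methides to 3-aryl and 3-alkyl dihydrocoumarins; the benzyloxy donor and the dioxygenated methide are new substrates within it. C3 is set by the catalyst, whose indane-fused backbone shields one face of the enolate so that the methide approaches the other. The step needs enantiofacial control at the enolate carbon and a single acylating oxygen: the first rests on the catalyst at low temperature and a low standing concentration of 7, the second is fixed because only the oxygen that carried silicon becomes a phenoxide, the other two being methyl ethers. The acidic C3–H is protected by the weakly basic medium, the low temperature and the buffered work-up.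

**Step 8**
Reactants: 11 (3R)-3-(benzyloxy)-6-bromo-5,7-dimethoxychroman-2-one
Product: 12 4-bromo-2-[(2R)-2-(benzyloxy)-3-hydroxy-3-methylbutyl]-3,5-dimethoxyphenol
Conditions: MeMgBr (4 equiv), LaCl3·2LiCl, THF, –78 → 0 °C; aq. NH4Cl
Reagents that add atoms: methylmagnesium bromide, C[Mg]Br
Why: Double Grignard addition to the aryl ester opens the lactone to the phenol and the tertiary carbinol, the lanthanum salt favouring addition over enolisation so that C3 should not epimerise, and the aryl bromide is inert to MeMgBr at this temperature.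

**Step 9**
Reactants: 12 4-bromo-2-[(2R)-2-(benzyloxy)-3-hydroxy-3-methylbutyl]-3,5-dimethoxyphenol
Product: 13 (3R)-3-(benzyloxy)-6-bromo-5,7-dimethoxy-2,2-dimethylchromane
Conditions: TsOH·H2O (10 mol%), toluene, 50 °C
Reagents that add atoms: none
Why: In this acid-catalysed cyclodehydration (intramolecular SN1 etherification) the tertiary carbinol ionises and the neighbouring phenol captures the cation to close ring B at O1–C2, with mild catalytic acid chosen so that capture outruns hydride shift or elimination, and the methyl ethers leave O1 as the only oxygen able to cyclise.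

**Step 10**
Reactants: 13 (3R)-3-(benzyloxy)-6-bromo-5,7-dimethoxy-2,2-dimethylchromane; 14 tributyl(1-ethoxyethenyl)stannane
Product: 16 1-[(3R)-3-(benzyloxy)-5,7-dimethoxy-2,2-dimethylchroman-6-yl]ethan-1-one, via ethoxyvinyl arene 15 (not isolated)
Conditions: Pd(P(t-Bu)3)2 (5 mol%), CsF, 1,4-dioxane, 100 °C; then 1 M HCl, THF, rt
Reagents that add atoms: water, O
Why: Stille coupling with the bulky electron-rich phosphine and fluoride activation, the conditions used for doubly ortho-substituted aryl bromides, should give the enol ether, whose mild acid hydrolysis gives the methyl ketone.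

**Step 11**
Reactants: 16 1-[(3R)-3-(benzyloxy)-5,7-dimethoxy-2,2-dimethylchroman-6-yl]ethan-1-one
Product: 17 1-[(3R)-3,5,7-trihydroxy-2,2-dimethylchroman-6-yl]ethan-1-one
Conditions: BBr3 (6 equiv), C6HMe5, CH2Cl2, –78 → 0 °C; then H2O
Reagents that add atoms: none
Why: Boron tribromide cleaves the benzyl ether and both carbonyl-flanking methyl ethers (Lewis acid ether cleavage) with pentamethylbenzene trapping the benzyl cation, while O1, para to the acetyl group and next to the boron-bound C3 oxygen, should resist ionisation so that ring B and C3 are kept.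

**Step 12**
Reactants: 18 methyl 3-oxopentanoate; 19 N-methoxy-N-methylpropanamide
Product: 20 methyl 4-methyl-3,5-dioxoheptanoate
Conditions: LiN(i-Pr)2 (2.1 equiv), THF, –78 → 0 °C; then 19, 0 °C → rt; aq. HCl
Reagents that add atoms: none
Why: The β-keto ester dianion is acylated at its γ-carbon by the Weinreb amide (Weiler dianion acylation), the stable tetrahedral intermediate preventing over-addition.

**Step 13**
Reactants: 20 methyl 4-methyl-3,5-dioxoheptanoate
Product: 21 6-ethyl-4-hydroxy-5-methyl-2H-pyran-2-one
Conditions: DBU, toluene, reflux; aq. HCl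
Reagents that add atoms: none
Why: Base-promoted enol lactonisation of the 3,5-diketo ester, in which the C5 enolate oxygen attacks the ester with loss of methanol, gives the 4-hydroxy-2-pyranone.

**Step 14**
Reactants: 17 1-[(3R)-3,5,7-trihydroxy-2,2-dimethylchroman-6-yl]ethan-1-one; 21 6-ethyl-4-hydroxy-5-methyl-2H-pyran-2-one
Product: 24 3-{[(3R)-6-acetyl-3,5,7-trihydroxy-2,2-dimethylchroman-8-yl]methyl}-6-ethyl-4-hydroxy-5-methyl-2H-pyran-2-one, via pyranone Mannich base 22 (not isolated), via methylidene pyrandione 23 (not isolated)
Conditions: 21, [Me2N=CH2]I (1.0 equiv), MeCN, rt; then 17, 60 °C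
Reagents that add atoms: N,N-dimethylmethyleneiminium iodide (Eschenmoser's salt), C=[N+](C)C.[I-]
Why: A Mannich reaction at C3 of the pyranone followed by loss of dimethylamine gives a methylidene dione that is trapped in a Michael (Friedel–Crafts type) addition by C8 of 17, the only free and strongly activated ring carbon, a reaction type established for methylene-bridged acylphloroglucinol–pyranone heterodimers.

**Compound list**
1 | 2-bromo-1,3-dimethoxybenzene | COc1cccc(OC)c1Br | starting material
2 | 2-(4-bromo-3,5-dimethoxyphenyl)-4,4,5,5-tetramethyl-1,3,2-dioxaborolane | COc1cc(B2OC(C)(C)C(C)(C)O2)cc(OC)c1Br | intermediate (not isolated)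
3 | 4-bromo-3,5-dimethoxyphenol | COc1cc(O)cc(OC)c1Br | intermediate
4 | 3-bromo-6-hydroxy-2,4-dimethoxybenzaldehyde | COc1cc(O)c(C=O)c(OC)c1Br | intermediate
5 | 3-bromo-6-{[tert-butyl(dimethyl)silyl]oxy}-2,4-dimethoxybenzaldehyde | COc1cc(O[Si](C)(C)C(C)(C)C)c(C=O)c(OC)c1Br | intermediate
6 | (3-bromo-6-{[tert-butyl(dimethyl)silyl]oxy}-2,4-dimethoxyphenyl)methanol | COc1cc(O[Si](C)(C)C(C)(C)C)c(CO)c(OC)c1Br | intermediate
7 | [4-bromo-2-(bromomethyl)-3,5-dimethoxyphenoxy](tert-butyl)dimethylsilane | CC(C)(C)[Si](C)(C)Oc1cc(OC)c(Br)c(OC)c1CBr | intermediate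
8 | benzyloxyacetyl chloride | O=C(Cl)COCc1ccccc1 | starting material
9 | 2-(benzyloxy)-1-(1H-imidazol-1-yl)ethan-1-one | O=C(COCc1ccccc1)n1ccnc1 | intermediate
10 | 4-bromo-3,5-dimethoxy-6-methylidenecyclohexa-2,4-dien-1-one | C=C1C(=O)C=C(OC)C(Br)=C1OC | intermediate (not isolated)
11 | (3R)-3-(benzyloxy)-6-bromo-5,7-dimethoxychroman-2-one | O=C1Oc2cc(OC)c(Br)c(OC)c2C[C@H]1OCc1ccccc1 | intermediate
12 | 4-bromo-2-[(2R)-2-(benzyloxy)-3-hydroxy-3-methylbutyl]-3,5-dimethoxyphenol | COc1cc(O)c(C[C@H](C(C)(C)O)OCc2ccccc2)c(OC)c1Br | intermediate
13 | (3R)-3-(benzyloxy)-6-bromo-5,7-dimethoxy-2,2-dimethylchromane | CC1(C)Oc2cc(OC)c(Br)c(OC)c2C[C@H]1OCc1ccccc1 | intermediate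
14 | tributyl(1-ethoxyethenyl)stannane | CCCC[Sn](CCCC)(CCCC)C(=C)OCC | starting material
15 | (3R)-3-(benzyloxy)-6-(1-ethoxyethenyl)-5,7-dimethoxy-2,2-dimethylchromane | CC1(C)Oc2cc(OC)c(C(=C)OCC)c(OC)c2C[C@H]1OCc1ccccc1 | intermediate (not isolated)
16 | 1-[(3R)-3-(benzyloxy)-5,7-dimethoxy-2,2-dimethylchroman-6-yl]ethan-1-one | CC1(C)Oc2cc(OC)c(C(C)=O)c(OC)c2C[C@H]1OCc1ccccc1 | intermediate
17 | 1-[(3R)-3,5,7-trihydroxy-2,2-dimethylchroman-6-yl]ethan-1-one | CC1(C)Oc2cc(O)c(C(C)=O)c(O)c2C[C@H]1O | intermediate
18 | methyl 3-oxopentanoate | CCC(=O)CC(=O)OC | starting material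
19 | N-methoxy-N-methylpropanamide | CCC(=O)N(C)OC | starting material
20 | methyl 4-methyl-3,5-dioxoheptanoate | CCC(=O)C(C)C(=O)CC(=O)OC | intermediate
21 | 6-ethyl-4-hydroxy-5-methyl-2H-pyran-2-one | CCc1oc(=O)cc(O)c1C | intermediate
22 | 3-[(dimethylamino)methyl]-6-ethyl-4-hydroxy-5-methyl-2H-pyran-2-one | CCc1oc(=O)c(CN(C)C)c(O)c1C | intermediate (not isolated)
23 | 6-ethyl-5-methyl-3-methylidene-2H-pyran-2,4(3H)-dione | CCC1=C(C)C(=O)C(=C)C(=O)O1 | intermediate (not isolated)
24 | 3-{[(3R)-6-acetyl-3,5,7-trihydroxy-2,2-dimethylchroman-8-yl]methyl}-6-ethyl-4-hydroxy-5-methyl-2H-pyran-2-one | CCc1oc(=O)c(Cc2c(O)c(C(C)=O)c(O)c3c2OC(C)(C)[C@H](O)C3)c(O)c1C | target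

**Step count**
Total: 14 steps. Longest linear sequence: 11 steps (steps 1–5, 7–11 and 14).

**Steps most likely to fail**

Step 7. The carbene may be benzylated irreversibly by 7 before fluoride has released the methide. The benzyloxy donor may also enolise too slowly, so that the methide oligomerises, or a catalyst-free addition may erode the enantiomeric purity. The lactone can also lose configuration at C3 by enolisation during isolation. The fallback makes the same two bonds one after the other with an auxiliary; it sets out from 7 and 8 and comes back at 11. Acid chloride 8 would acylate lithiated (4S)-4-benzyl-1,3-oxazolidin-2-one (n-BuLi, THF, –78 °C) to give (4S)-4-benzyl-3-[(benzyloxy)acetyl]-1,3-oxazolidin-2-one F1. Its sodium enolate (NaN(SiMe3)2, THF, –78 °C) would be alkylated by bromide 7 from the face opposite the benzyl group (Evans glycolate alkylation, C3–C4) to give (4S)-4-benzyl-3-[(2R)-2-(benzyloxy)-3-(3-bromo-6-{[tert-butyl(dimethyl)silyl]oxy}-2,4-dimethoxyphenyl)propanoyl]-1,3-oxazolidin-2-one F2. n-Bu4NF buffered with AcOH would then free the phenol, which closes onto the exocyclic imide carbonyl (O1–C2), expels the auxiliary and gives lactone 11.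

Step 10. Oxidative addition of the zerovalent palladium complex and the subsequent transmetallation may both be slow at a bromide flanked by two methoxy groups on a fully substituted ring, so that protodebromination or stannane homocoupling takes over. The fallback replaces the cross-coupling by organolithium chemistry; it sets out from 13 and comes back at 16. Bromine–lithium exchange on 13 (n-BuLi, THF, –78 °C) gives an aryllithium held by the two ortho methoxy groups. Addition to acetaldehyde would give 1-[(3R)-3-(benzyloxy)-5,7-dimethoxy-2,2-dimethylchroman-6-yl]ethan-1-ol F3 as a mixture of carbinol epimers, and Dess–Martin periodinane oxidation would give ketone 16.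

Step 14. The methylidene dione may be captured by a second molecule of pyranone faster than by the chroman, giving the symmetrical bis-pyranone, or residual iminium salt may aminomethylate 17 and stall the sequence. The fallback reverses the roles of the two halves; it sets out from 17 and comes back at 24. Chroman 17 would first be aminomethylated at C8 with [Me2N=CH2]I (CH2Cl2, rt) to give 1-[(3R)-8-[(dimethylamino)methyl]-3,5,7-trihydroxy-2,2-dimethylchroman-6-yl]ethan-1-one F4. Heating F4 with pyranone 21 (1,4-dioxane, 100 °C) would expel dimethylamine to give the ortho-quinone methide of ring A, to which C3 of the pyranone adds to give 24.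

**Further compounds**
F1 | step 7 | (4S)-4-benzyl-3-[(benzyloxy)acetyl]-1,3-oxazolidin-2-one | O=C(COCc1ccccc1)N1[C@@H](Cc2ccccc2)COC1=O
F2 | step 7 | (4S)-4-benzyl-3-[(2R)-2-(benzyloxy)-3-(3-bromo-6-{[tert-butyl(dimethyl)silyl]oxy}-2,4-dimethoxyphenyl)propanoyl]-1,3-oxazolidin-2-one | O=C([C@@H](Cc1c(O[Si](C)(C)C(C)(C)C)cc(OC)c(Br)c1OC)OCc1ccccc1)N1[C@@H](Cc2ccccc2)COC1=O
F3 | step 10 | 1-[(3R)-3-(benzyloxy)-5,7-dimethoxy-2,2-dimethylchroman-6-yl]ethan-1-ol | CC1(C)Oc2cc(OC)c(C(C)O)c(OC)c2C[C@H]1OCc1ccccc1
F4 | step 14 | 1-[(3R)-8-[(dimethylamino)methyl]-3,5,7-trihydroxy-2,2-dimethylchroman-6-yl]ethan-1-one | CC1(C)Oc2c(CN(C)C)c(O)c(C(C)=O)c(O)c2C[C@H]1O
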